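## Retrosynthetic overview

1. Numbering used throughout: C1(=O)-O2-C3(guaiacyl)-C3a-C4H2-O5-C6(catechol)-C6a. The target comes from a protected furofuranone (TBS on the guaiacyl OH, two acetates on the catechol), which is unmasked last under non-basic conditions.
2. Key disconnection (new step): C3a-C4 and C3-O2 are cut together, giving an acyclic MOM-protected syn-aldol imide. In the forward direction an oxonium-Prins closure forms the tetrahydrofuran ring first. The imide carbonyl then captures the benzylic cation, which closes the lactone ring, expels the auxiliary and sets C3a and C3.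
3. C6-C6a comes from an Evans syn aldol of an (E)-styrylacetyl oxazolidinone with 3,4-diacetoxybenzaldehyde (sets C6 and C6a).
4. The imide comes from (S)-4-benzyloxazolidin-2-one and an (E)-4-arylbut-3-enoic acid, which is made by a Wittig reaction of O-TBS-vanillin.

Assumption: carbon-skeleton building blocks and the auxiliary are numbered. Simple reagents that only deliver a protecting group or one atom (TBSCl, Ac2O, MOMCl, water) are named under "Reagents that add atoms" and are not numbered.

## Route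

Step 1
Reactants: 1 vanillin
Product: 2 4-(tert-butyldimethylsilyloxy)-3-methoxybenzaldehyde
Conditions: TBSCl, imidazole, DMF, rt
Reagents that add atoms: tert-butyldimethylsilyl chloride (TBSCl), CC(C)(C)[Si](C)(C)Cl
Why: Imidazole-promoted silyl ether formation masks the acidic phenol, keeps this ring electron-rich for step 7, and allows a final fluoride release that avoids base and hydrogenolysis; no stereocentre is involved.

Step 2
Reactants: 2 4-(tert-butyldimethylsilyloxy)-3-methoxybenzaldehyde; 3 (2-carboxyethyl)triphenylphosphonium bromide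
Product: 5 (E)-4-[4-(tert-butyldimethylsilyloxy)-3-methoxyphenyl]but-3-enoic acid, via ylide carboxylate 4 (not isolated)
Conditions: NaHMDS (2 equiv per 3), THF, 0 °C; then 2, -78 °C to rt; 1 M HCl work-up
Reagents that add atoms: none
Why: The Wittig olefination of an aromatic aldehyde with the carboxylate-bearing ylide gives the β,γ-unsaturated acid mainly as the styrene-conjugated (E)-alkene, and the aryl silyl ether tolerates the non-nucleophilic amide base.

Step 3
Reactants: 5 (E)-4-[4-(tert-butyldimethylsilyloxy)-3-methoxyphenyl]but-3-enoic acid; 6 (S)-4-benzyloxazolidin-2-one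
Product: 8 (S)-4-benzyl-3-{(E)-4-[4-(tert-butyldimethylsilyloxy)-3-methoxyphenyl]but-3-enoyl}oxazolidin-2-one, via mixed pivalic anhydride 7 (not isolated)
Conditions: PivCl, Et3N, THF, -20 °C; then LiCl, 6, rt
Reagents that add atoms: none
Why: Mixed-anhydride N-acylation of the Evans auxiliary under LiCl/Et3N needs no strong base, so the alkene neither migrates nor isomerises and attack occurs at the less hindered carbonyl of the anhydride.

Step 4
Reactants: 9 3,4-dihydroxybenzaldehyde
Product: 10 3,4-diacetoxybenzaldehyde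
Conditions: Ac2O, pyridine, cat. DMAP, CH2Cl2, 0 °C to rt
Reagents that add atoms: acetic anhydride, CC(=O)OC(C)=O
Why: O-acetylation of the catechol deliberately makes this ring electron-poor, which raises the aldehyde reactivity in step 5 and suppresses benzylic ionisation at C6 in step 7.

Step 5
Reactants: 8 (S)-4-benzyl-3-{(E)-4-[4-(tert-butyldimethylsilyloxy)-3-methoxyphenyl]but-3-enoyl}oxazolidin-2-one; 10 3,4-diacetoxybenzaldehyde
Product: 13 (S)-4-benzyl-3-{(2S,3E)-2-[(S)-(3,4-diacetoxyphenyl)(hydroxy)methyl]-4-[4-(tert-butyldimethylsilyloxy)-3-methoxyphenyl]but-3-enoyl}oxazolidin-2-one, via boron dienolate 11 (not isolated), via boron aldolate 12 (not isolated)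
Conditions: Bu2BOTf, Et3N, CH2Cl2, -78 to 0 °C; then 10, -78 to -10 °C; pH 7 buffer/MeOH work-up (no H2O2)
Reagents that add atoms: none
Why: In this Evans syn aldol the (Z)-boron dienolate reacts at its α-carbon through a Zimmerman-Traxler chair on the face away from the benzyl group, which sets the future C6a (S) and C6 (S) and regenerates the (E)-styrene, while the peroxide-free work-up spares the aryl acetates.

Step 6
Reactants: 13 (S)-4-benzyl-3-{(2S,3E)-2-[(S)-(3,4-diacetoxyphenyl)(hydroxy)methyl]-4-[4-(tert-butyldimethylsilyloxy)-3-methoxyphenyl]but-3-enoyl}oxazolidin-2-one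
Product: 14 (S)-4-benzyl-3-{(2S,3E)-2-[(S)-(3,4-diacetoxyphenyl)(methoxymethoxy)methyl]-4-[4-(tert-butyldimethylsilyloxy)-3-methoxyphenyl]but-3-enoyl}oxazolidin-2-one
Conditions: MOMCl, iPr2NEt, cat. Bu4NI, CH2Cl2, 0 °C to rt
Reagents that add atoms: chloromethyl methyl ether (MOMCl), COCCl
Why: MOM ether formation (O-alkylation with an α-chloro ether under a hindered amine) places the future C4 carbon on the C6 oxygen without touching either stereocentre, and the base is too weak for retro-aldol, enolisation or acetate cleavage.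

Step 7
Reactants: 14 (S)-4-benzyl-3-{(2S,3E)-2-[(S)-(3,4-diacetoxyphenyl)(methoxymethoxy)methyl]-4-[4-(tert-butyldimethylsilyloxy)-3-methoxyphenyl]but-3-enoyl}oxazolidin-2-one
Product: 17 (3S,3aR,6S,6aS)-6-(3,4-diacetoxyphenyl)-3-[4-(tert-butyldimethylsilyloxy)-3-methoxyphenyl]tetrahydro-1H,3H-furo[3,4-c]furan-1-one, via oxocarbenium triflate 15 (not isolated), via bicyclic imidate triflate 16 (not isolated)
Conditions: TMSOTf (1.3 equiv), 4 Å MS, CH2Cl2 (0.02 M), -78 to -20 °C; then aq NaHCO3, 0 °C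
Reagents that add atoms: water, O
Why: Proposed new method: TMSOTf silylates the less hindered methoxy oxygen of the MOM acetal and releases the formaldehyde-level oxocarbenium ion 15, which attacks the internal carbon of the electron-rich (E)-styrene in a 5-exo Markovnikov oxonium-Prins closure of the tetrahydrofuran (only this mode puts the charge on the p-silyloxybenzylic carbon), and the exocyclic imide carbonyl oxygen on the adjacent carbon captures that carbon from the opposite alkene face as in a halolactonisation, so anti addition to the (E)-alkene gives the trans C3-aryl/C4 relationship (C3 S, aryl exo); only the rotamer leading to the cis-fused bicycle (C3a R) can be captured, whereas the trans cation reverts by retro-Prins or reversible proton loss, and any six-ring capture of 15 by the same carbonyl is a reversible resting state; C6 and C6a stay intact because the two acetates shut down benzylic ionisation, 2-oxonia-Cope scrambling and Friedel-Crafts closure on the catechol ring, and water finally hydrolyses imidate 16 to the lactone with loss of the auxiliary; the closest known reaction types are the oxonium-Prins cyclisation of styrenyl homoallylic alcohols with halide capture and the halolactonisation of 4-arylbut-3-enoic acids and unsaturated N-acyl oxazolidinones, but a tethered carbon electrophile from a MOM ether combined with auxiliary-expelling lactone capture has not been shown.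

Step 8
Reactants: 17 (3S,3aR,6S,6aS)-6-(3,4-diacetoxyphenyl)-3-[4-(tert-butyldimethylsilyloxy)-3-methoxyphenyl]tetrahydro-1H,3H-furo[3,4-c]furan-1-one
Product: 18 (3S,3aR,6S,6aS)-3-[4-(tert-butyldimethylsilyloxy)-3-methoxyphenyl]-6-(3,4-dihydroxyphenyl)tetrahydro-1H,3H-furo[3,4-c]furan-1-one
Conditions: H2NNH2·AcOH (2.5 equiv), DMF, 0 °C to rt, argon
Reagents that add atoms: none
Why: Buffered hydrazinolysis cleaves the activated aryl acetates much faster than the alkyl γ-lactone in a reducing medium that protects the catechol, and the still silylated guaiacyl ring cannot form a quinone methide, so C3 is not scrambled.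

Step 9
Reactants: 18 (3S,3aR,6S,6aS)-3-[4-(tert-butyldimethylsilyloxy)-3-methoxyphenyl]-6-(3,4-dihydroxyphenyl)tetrahydro-1H,3H-furo[3,4-c]furan-1-one
Product: 19 (3S,3aR,6S,6aS)-6-(3,4-dihydroxyphenyl)-3-(4-hydroxy-3-methoxyphenyl)tetrahydro-1H,3H-furo[3,4-c]furan-1-one
Conditions: TBAF, AcOH (1:1.5), THF, 0 °C, argon
Reagents that add atoms: none
Why: Fluoride-mediated desilylation of the aryl silyl ether, buffered with acetic acid, keeps the liberated phenols protonated, so neither quinone methide formation at C3 nor catechol oxidation competes and all four stereocentres are retained.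

## Compound list

1 | vanillin (4-hydroxy-3-methoxybenzaldehyde) | COc1cc(C=O)ccc1O | starting material
2 | 4-(tert-butyldimethylsilyloxy)-3-methoxybenzaldehyde | COc1cc(C=O)ccc1O[Si](C)(C)C(C)(C)C | intermediate
3 | (2-carboxyethyl)triphenylphosphonium bromide | OC(=O)CC[P+](c1ccccc1)(c1ccccc1)c1ccccc1.[Br-] | starting material
4 | ylide carboxylate, sodium 3-(triphenylphosphoranylidene)propanoate (not isolated) | [Na+].[O-]C(=O)CC=P(c1ccccc1)(c1ccccc1)c1ccccc1 | intermediate
5 | (E)-4-[4-(tert-butyldimethylsilyloxy)-3-methoxyphenyl]but-3-enoic acid | OC(=O)C/C=C/c1ccc(O[Si](C)(C)C(C)(C)C)c(OC)c1 | intermediate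
6 | (S)-4-benzyloxazolidin-2-one | O=C1OC[C@H](Cc2ccccc2)N1 | starting material
7 | mixed pivalic anhydride of 5 (not isolated) | CC(C)(C)C(=O)OC(=O)C/C=C/c1ccc(O[Si](C)(C)C(C)(C)C)c(OC)c1 | intermediate
8 | (S)-4-benzyl-3-{(E)-4-[4-(tert-butyldimethylsilyloxy)-3-methoxyphenyl]but-3-enoyl}oxazolidin-2-one | O=C1OC[C@H](Cc2ccccc2)N1C(=O)C/C=C/c3ccc(O[Si](C)(C)C(C)(C)C)c(OC)c3 | intermediate
9 | 3,4-dihydroxybenzaldehyde | O=Cc1ccc(O)c(O)c1 | starting material
10 | 3,4-diacetoxybenzaldehyde | O=Cc1ccc(OC(C)=O)c(OC(C)=O)c1 | intermediate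
11 | boron dienolate, (Z)-O-dibutylboryl dienolate of 8 (not isolated) | CCCCB(CCCC)O/C(N1C(=O)OC[C@@H]1Cc2ccccc2)=C\C=C\c3ccc(O[Si](C)(C)C(C)(C)C)c(OC)c3 | intermediate
12 | boron aldolate, O-dibutylboryl derivative of 13 (not isolated) | O=C1OC[C@H](Cc2ccccc2)N1C(=O)[C@@H](/C=C/c3ccc(O[Si](C)(C)C(C)(C)C)c(OC)c3)[C@H](OB(CCCC)CCCC)c4ccc(OC(C)=O)c(OC(C)=O)c4 | intermediate
13 | (S)-4-benzyl-3-{(2S,3E)-2-[(S)-(3,4-diacetoxyphenyl)(hydroxy)methyl]-4-[4-(tert-butyldimethylsilyloxy)-3-methoxyphenyl]but-3-enoyl}oxazolidin-2-one (Evans syn aldol adduct) | O=C1OC[C@H](Cc2ccccc2)N1C(=O)[C@@H](/C=C/c3ccc(O[Si](C)(C)C(C)(C)C)c(OC)c3)[C@H](O)c4ccc(OC(C)=O)c(OC(C)=O)c4 | intermediate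
14 | (S)-4-benzyl-3-{(2S,3E)-2-[(S)-(3,4-diacetoxyphenyl)(methoxymethoxy)methyl]-4-[4-(tert-butyldimethylsilyloxy)-3-methoxyphenyl]but-3-enoyl}oxazolidin-2-one (MOM ether) | O=C1OC[C@H](Cc2ccccc2)N1C(=O)[C@@H](/C=C/c3ccc(O[Si](C)(C)C(C)(C)C)c(OC)c3)[C@H](OCOC)c4ccc(OC(C)=O)c(OC(C)=O)c4 | intermediate
15 | oxocarbenium triflate, O-methylidene oxonium ion from 14 (not isolated) | O=C1OC[C@H](Cc2ccccc2)N1C(=O)[C@@H](/C=C/c3ccc(O[Si](C)(C)C(C)(C)C)c(OC)c3)[C@H]([O+]=C)c4ccc(OC(C)=O)c(OC(C)=O)c4.[O-]S(=O)(=O)C(F)(F)F | intermediate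
16 | bicyclic imidate triflate, cis-fused furofuran in which C1 carries the oxazolidinone nitrogen and is doubly bonded to O2 (not isolated) | COc1cc([C@H]2[O+]=C(N4C(=O)OC[C@@H]4Cc5ccccc5)[C@H]3[C@@H]2CO[C@@H]3c6ccc(OC(C)=O)c(OC(C)=O)c6)ccc1O[Si](C)(C)C(C)(C)C.[O-]S(=O)(=O)C(F)(F)F | intermediate
17 | (3S,3aR,6S,6aS)-6-(3,4-diacetoxyphenyl)-3-[4-(tert-butyldimethylsilyloxy)-3-methoxyphenyl]tetrahydro-1H,3H-furo[3,4-c]furan-1-one | COc1cc([C@H]2OC(=O)[C@H]3[C@@H]2CO[C@@H]3c2ccc(OC(C)=O)c(OC(C)=O)c2)ccc1O[Si](C)(C)C(C)(C)C | intermediate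
18 | (3S,3aR,6S,6aS)-3-[4-(tert-butyldimethylsilyloxy)-3-methoxyphenyl]-6-(3,4-dihydroxyphenyl)tetrahydro-1H,3H-furo[3,4-c]furan-1-one | COc1cc([C@H]2OC(=O)[C@H]3[C@@H]2CO[C@@H]3c2ccc(O)c(O)c2)ccc1O[Si](C)(C)C(C)(C)C | intermediate
19 | (3S,3aR,6S,6aS)-6-(3,4-dihydroxyphenyl)-3-(4-hydroxy-3-methoxyphenyl)tetrahydro-1H,3H-furo[3,4-c]furan-1-one (CNP0268159.1) | COc1cc([C@H]2OC(=O)[C@H]3[C@@H]2CO[C@@H]3c2ccc(O)c(O)c2)ccc1O | target

## Step count and risks

Total step count: 9.
Longest linear sequence: 8 steps (1, 2, 3, 5, 6, 7, 8, 9, starting from vanillin).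

The three steps most likely to fail:

**Step 7 (the proposed new cascade).**
- Risks: the Prins closure may give the trans tetrahydrofuran cation, which then eliminates; the imide carbonyl may capture the cation too slowly; the MOM group may simply be lost.
- Fallback (known chemistry): it sets out from 2 and 9 and comes back at 19.
- An L-proline-catalysed cross-aldol of commercial methyl 4-oxobutanoate with 2 is followed by NaBH4 reduction in the same pot. Spontaneous lactonisation gives (4R)-4-{(R)-[4-(tert-butyldimethylsilyloxy)-3-methoxyphenyl](hydroxy)methyl}dihydrofuran-2(3H)-one F1. This sets C3a; the anti carbinol centre is corrected later.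
- TESOTf/2,6-lutidine converts F1 into (4R)-4-{(R)-[4-(tert-butyldimethylsilyloxy)-3-methoxyphenyl](triethylsilyloxy)methyl}dihydrofuran-2(3H)-one F2.
- Compound 9 with TBSCl/imidazole gives 3,4-bis(tert-butyldimethylsilyloxy)benzaldehyde F3.
- LiHMDS enolisation of F2 and addition to F3, anti to the side chain, gives (3S,4R)-3-{[3,4-bis(tert-butyldimethylsilyloxy)phenyl](hydroxy)methyl}-4-{(R)-[4-(tert-butyldimethylsilyloxy)-3-methoxyphenyl](triethylsilyloxy)methyl}dihydrofuran-2(3H)-one F4. It forms as inconsequential carbinol epimers.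
- TFA in wet CH2Cl2 at 0 °C removes the TES group. Translactonisation follows, and the freed primary alcohol closes by SN1 onto the electron-rich C6 benzylic cation. With acid equilibration of the benzylic lactone centre, the material converges on (3S,3aR,6S,6aS)-6-[3,4-bis(tert-butyldimethylsilyloxy)phenyl]-3-[4-(tert-butyldimethylsilyloxy)-3-methoxyphenyl]tetrahydro-1H,3H-furo[3,4-c]furan-1-one F5.
- TBAF/AcOH as in step 9 then gives 19.

**Step 5 (aldol of the styrylacetyl imide).**
- Risks: γ-attack of the dienolate, alkene migration, or retro-aldol.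
- Fallback: the styrene is installed after the aldol. It sets out from 6, 10 and 2 and comes back at 13.
- Compound 6 is acylated (n-BuLi, crotonyl chloride) to (S)-4-benzyl-3-[(E)-but-2-enoyl]oxazolidin-2-one F6.
- The well-established deconjugative boron aldol (Bu2BOTf, Et3N) of F6 with 10 gives (S)-4-benzyl-3-{(2S)-2-[(S)-(3,4-diacetoxyphenyl)(hydroxy)methyl]but-3-enoyl}oxazolidin-2-one F7.
- Compound 2 is methylenated (Ph3P=CH2) to 4-(tert-butyldimethylsilyloxy)-3-methoxystyrene F8.
- (E)-selective cross metathesis of F7 with F8 (second-generation Hoveyda-Grubbs catalyst, CH2Cl2, reflux) gives 13.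

**Step 9 (final desilylation).**
- Risks: the p-hydroxybenzylic lactone can open to a quinone methide and epimerise at C3, and the free catechol can oxidise in a fluoride medium.
- Fallback: the order of unmasking is reversed and the last step becomes an enzymatic one. It sets out from 17 and comes back at 19.
- HF·pyridine in THF at 0 °C (acidic medium, acetates intact) gives (3S,3aR,6S,6aS)-6-(3,4-diacetoxyphenyl)-3-(4-hydroxy-3-methoxyphenyl)tetrahydro-1H,3H-furo[3,4-c]furan-1-one F9.
- Immobilised Candida antarctica lipase B with n-butanol in MTBE at 35 °C then transfers both acetyl groups to butanol under neutral, base-free conditions to give 19.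

## Further compounds

F1 | step 7 | (4R)-4-{(R)-[4-(tert-butyldimethylsilyloxy)-3-methoxyphenyl](hydroxy)methyl}dihydrofuran-2(3H)-one | O=C1C[C@H](CO1)[C@@H](O)c1ccc(O[Si](C)(C)C(C)(C)C)c(OC)c1
F2 | step 7 | (4R)-4-{(R)-[4-(tert-butyldimethylsilyloxy)-3-methoxyphenyl](triethylsilyloxy)methyl}dihydrofuran-2(3H)-one | O=C1C[C@H](CO1)[C@@H](O[Si](CC)(CC)CC)c1ccc(O[Si](C)(C)C(C)(C)C)c(OC)c1
F3 | step 7 | 3,4-bis(tert-butyldimethylsilyloxy)benzaldehyde | O=Cc1ccc(O[Si](C)(C)C(C)(C)C)c(O[Si](C)(C)C(C)(C)C)c1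
F4 | step 7 | (3S,4R)-3-{[3,4-bis(tert-butyldimethylsilyloxy)phenyl](hydroxy)methyl}-4-{(R)-[4-(tert-butyldimethylsilyloxy)-3-methoxyphenyl](triethylsilyloxy)methyl}dihydrofuran-2(3H)-one (carbinol epimers) | O=C1[C@H](C(O)c2ccc(O[Si](C)(C)C(C)(C)C)c(O[Si](C)(C)C(C)(C)C)c2)[C@H](CO1)[C@@H](O[Si](CC)(CC)CC)c1ccc(O[Si](C)(C)C(C)(C)C)c(OC)c1
F5 | step 7 | (3S,3aR,6S,6aS)-6-[3,4-bis(tert-butyldimethylsilyloxy)phenyl]-3-[4-(tert-butyldimethylsilyloxy)-3-methoxyphenyl]tetrahydro-1H,3H-furo[3,4-c]furan-1-one | COc1cc([C@H]2OC(=O)[C@H]3[C@@H]2CO[C@@H]3c2ccc(O[Si](C)(C)C(C)(C)C)c(O[Si](C)(C)C(C)(C)C)c2)ccc1O[Si](C)(C)C(C)(C)C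
F6 | step 5 | (S)-4-benzyl-3-[(E)-but-2-enoyl]oxazolidin-2-one | C/C=C/C(=O)N1C(=O)OC[C@@H]1Cc1ccccc1
F7 | step 5 | (S)-4-benzyl-3-{(2S)-2-[(S)-(3,4-diacetoxyphenyl)(hydroxy)methyl]but-3-enoyl}oxazolidin-2-one | O=C1OC[C@H](Cc2ccccc2)N1C(=O)[C@@H](C=C)[C@H](O)c1ccc(OC(C)=O)c(OC(C)=O)c1
F8 | step 5 | 4-(tert-butyldimethylsilyloxy)-3-methoxystyrene | C=Cc1ccc(O[Si](C)(C)C(C)(C)C)c(OC)c1
F9 | step 9 | (3S,3aR,6S,6aS)-6-(3,4-diacetoxyphenyl)-3-(4-hydroxy-3-methoxyphenyl)tetrahydro-1H,3H-furo[3,4-c]furan-1-one | COc1cc([C@H]2OC(=O)[C@H]3[C@@H]2CO[C@@H]3c2ccc(OC(C)=O)c(OC(C)=O)c2)ccc1O
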